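Everything rests on cutting the C12–C13 bond of the oxocene (chain atoms C1, alkyne CH, to C15, ethyl CH3). In the ring O7–C7–C8–C9=C10–C11–C12–C13, the ether carbon C13 sits next to the heteroatom-bearing C12, which is what remains when a C12 ketyl adds to the β-carbon of a β-alkoxyacrylate carried on O7. One SmI2 reduction therefore closes the eight-membered ring and sets C12 and C13 relative to C7. The precursor is an open-chain (E)-β-alkoxyacrylate of a (2R,4Z)-heptenol bearing the C12 aldehyde and a p-methoxybenzyl ether on O6, removable later without touching the ring alkene. Inversion at C12, reduction of the ester arm to ethyl and side-chain growth from C6 finish the route.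

Key step: step 8

Remark: oxocene names use fixed ring locants O1, C2 (= C13), C3 (= C12), C5=C6 (= C10=C9) and C8 (= C7) so that descriptors can be compared from compound to compound; the trans-hydroxy ester 13 is assumed to be isolable without lactonization after a neutral work-up.

Step 1
Reactants: 1 but-3-yn-1-ol
Product: 2 tert-butyl(but-3-yn-1-yloxy)dimethylsilane
Conditions: TBSCl, imidazole, DMF, 0 °C → rt
Reagents that add atoms: tert-butyldimethylsilyl chloride, CC(C)(C)[Si](C)(C)Cl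
Why: Silyl ether formation on an unhindered primary alcohol masks the C12 oxygen before the acetylide is made; no stereocentre is involved.

Step 2
Reactants: 3 (S)-glycidol
Product: 5 (2R)-2-{[(4-methoxybenzyl)oxy]methyl}oxirane, via sodium alkoxide of (S)-glycidol 4 (not isolated)
Conditions: NaH, THF/DMF, 0 °C; then PMBCl, Bu4NI (cat.), 0 °C → rt
Reagents that add atoms: 4-methoxybenzyl chloride, COc1ccc(CCl)cc1
Why: Williamson etherification of the alkoxide with the benzylic chloride leaves the oxirane carbon untouched, the descriptor changing from S to R only through the CIP priorities.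

Step 3
Reactants: 2 tert-butyl(but-3-yn-1-yloxy)dimethylsilane; 5 (2R)-2-{[(4-methoxybenzyl)oxy]methyl}oxirane
Product: 7 (2R)-7-[(tert-butyldimethylsilyl)oxy]-1-[(4-methoxybenzyl)oxy]hept-4-yn-2-ol, via lithium 4-[(tert-butyldimethylsilyl)oxy]but-1-yn-1-ide 6 (not isolated)
Conditions: n-BuLi, THF, −78 °C; BF3·OEt2; then 5, −78 °C
Reagents that add atoms: none
Why: Yamaguchi–Hirao alkynylation, in which BF3 activates the epoxide and the lithium acetylide opens it at the unsubstituted carbon, forms C8–C9 and carries the C7 stereocentre over from 5 unchanged.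

Step 4
Reactants: 7 (2R)-7-[(tert-butyldimethylsilyl)oxy]-1-[(4-methoxybenzyl)oxy]hept-4-yn-2-ol
Product: 8 (2R,4Z)-7-[(tert-butyldimethylsilyl)oxy]-1-[(4-methoxybenzyl)oxy]hept-4-en-2-ol
Conditions: H2 (1 atm), Pd/CaCO3 poisoned with Pb(OAc)2 (Lindlar catalyst), quinoline, EtOAc, rt
Reagents that add atoms: none
Why: Lindlar semihydrogenation delivers H2 syn on the poisoned palladium surface, giving the Z-C9=C10 alkene without hydrogenolysis of the PMB ether.

Step 5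
Reactants: 8 (2R,4Z)-7-[(tert-butyldimethylsilyl)oxy]-1-[(4-methoxybenzyl)oxy]hept-4-en-2-ol; 9 ethyl propiolate
Product: 10 ethyl (2E)-3-{[(2R,4Z)-7-[(tert-butyldimethylsilyl)oxy]-1-[(4-methoxybenzyl)oxy]hept-4-en-2-yl]oxy}prop-2-enoate
Conditions: N-methylmorpholine, CH2Cl2, rt
Reagents that add atoms: none
Why: Amine-mediated oxa-Michael addition of the C7 alcohol to the ynoate gives the (E)-β-alkoxyacrylate as the stable geometry, so the hindered ether is made without coupling two carbinols.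

Step 6
Reactants: 10 ethyl (2E)-3-{[(2R,4Z)-7-[(tert-butyldimethylsilyl)oxy]-1-[(4-methoxybenzyl)oxy]hept-4-en-2-yl]oxy}prop-2-enoate
Product: 11 ethyl (2E)-3-{[(2R,4Z)-7-hydroxy-1-[(4-methoxybenzyl)oxy]hept-4-en-2-yl]oxy}prop-2-enoate
Conditions: HF·pyridine, pyridine, THF, 0 °C → rt
Reagents that add atoms: none
Why: Fluoride desilylation of the primary TBS ether under buffered conditions leaves the vinylogous carbonate and the PMB ether intact.

Step 7
Reactants: 11 ethyl (2E)-3-{[(2R,4Z)-7-hydroxy-1-[(4-methoxybenzyl)oxy]hept-4-en-2-yl]oxy}prop-2-enoate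
Product: 12 ethyl (2E)-3-{[(2R,4Z)-1-[(4-methoxybenzyl)oxy]-7-oxohept-4-en-2-yl]oxy}prop-2-enoate
Conditions: Dess–Martin periodinane, NaHCO3, CH2Cl2, 0 °C → rt; filtered and used at once
Reagents that add atoms: none
Why: Buffered Dess–Martin oxidation gives the skipped (β,γ-unsaturated) aldehyde under neutral conditions that should not move the Z alkene into conjugation.

Step 8
Reactants: 12 ethyl (2E)-3-{[(2R,4Z)-1-[(4-methoxybenzyl)oxy]-7-oxohept-4-en-2-yl]oxy}prop-2-enoate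
Product: 13 ethyl 2-[(2R,3S,5Z,8R)-3-hydroxy-8-{[(4-methoxybenzyl)oxy]methyl}-3,4,7,8-tetrahydro-2H-oxocin-2-yl]acetate
Conditions: SmI2 (3 equiv), MeOH (3 equiv), THF, 0 °C → rt, slow addition of 12 to 0.005 M; pH 7 buffer work-up
Reagents that add atoms: none
Why: Proposed new method: SmI2 transfers one electron to the C12 aldehyde and the samarium ketyl, with the metal also bound to the acrylate carbonyl, adds through carbon to C13, the β-carbon of the (E)-β-alkoxyacrylate; a second SmI2 reduces the α-ester radical to a samarium enolate, and MeOH protonates it and the alkoxide. The closest known reaction type is the SmI2-induced ketyl cyclization of aldehydes onto β-alkoxyacrylates, which closes 2,3-trans tetrahydropyrans and oxepanes but has not been shown for an eight-membered ether. The oxocene closes in the 8-exo-trig mode, and the Z-C9=C10 alkene together with O7 removes transannular hydrogens and holds C12 within reach of C13. C12 and C13 arise together from the chelated transition state, in which the E acrylate places the ketyl oxygen trans to the CH2CO2Et arm (12S,13R), and their sense relative to the resident C7 centre comes from the CH2OPMB group lying pseudo-equatorial, which gives the 7,13-cis ether. The step needs ring closure to outrun simple carbonyl reduction and pinacol dimerization, which slow addition at high dilution should secure, and it needs the 7,13-cis, 12,13-trans diastereomer, which the E acrylate, the intact chelate (no HMPA) and the C7 substituent should secure.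

Step 9
Reactants: 13 ethyl 2-[(2R,3S,5Z,8R)-3-hydroxy-8-{[(4-methoxybenzyl)oxy]methyl}-3,4,7,8-tetrahydro-2H-oxocin-2-yl]acetate
Product: 14 (2R,3R,5Z,8R)-2-(2-ethoxy-2-oxoethyl)-8-{[(4-methoxybenzyl)oxy]methyl}-3,4,7,8-tetrahydro-2H-oxocin-3-yl 4-nitrobenzoate
Conditions: 4-nitrobenzoic acid, PPh3, DIAD, toluene, 0 °C → rt
Reagents that add atoms: 4-nitrobenzoic acid, O=C(O)c1ccc(cc1)[N+](=O)[O-]
Why: Mitsunobu esterification displaces the alkoxyphosphonium by SN2, inverting C12 from S to R so that its oxygen becomes cis to the C13 arm, as the final invertive bromination requires.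

Step 10
Reactants: 14 (2R,3R,5Z,8R)-2-(2-ethoxy-2-oxoethyl)-8-{[(4-methoxybenzyl)oxy]methyl}-3,4,7,8-tetrahydro-2H-oxocin-3-yl 4-nitrobenzoate
Product: 15 (2R,3R,5Z,8R)-2-(2-hydroxyethyl)-8-{[(4-methoxybenzyl)oxy]methyl}-3,4,7,8-tetrahydro-2H-oxocin-3-ol
Conditions: LiBH4, MeOH (1 equiv), THF, 0 °C → rt
Reagents that add atoms: none
Why: Borohydride ester reduction cleaves the activated aryl ester and reduces the ethyl ester to CH2CH2OH in one operation without touching the nitro group, the alkene or any stereocentre.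

Step 11
Reactants: 15 (2R,3R,5Z,8R)-2-(2-hydroxyethyl)-8-{[(4-methoxybenzyl)oxy]methyl}-3,4,7,8-tetrahydro-2H-oxocin-3-ol
Product: 16 2-[(2R,3R,5Z,8R)-3-hydroxy-8-{[(4-methoxybenzyl)oxy]methyl}-3,4,7,8-tetrahydro-2H-oxocin-2-yl]ethyl 4-methylbenzenesulfonate
Conditions: TsCl, Et3N, Me3N·HCl (cat.), CH2Cl2, 0 °C; taken on without storage
Reagents that add atoms: 4-methylbenzenesulfonyl chloride, Cc1ccc(cc1)S(=O)(=O)Cl
Why: Selective sulfonylation of the primary alcohol over the hindered ring carbinol activates C15, and the cold, weakly basic medium should keep the free C12 hydroxyl from displacing the tosylate.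

Step 12
Reactants: 16 2-[(2R,3R,5Z,8R)-3-hydroxy-8-{[(4-methoxybenzyl)oxy]methyl}-3,4,7,8-tetrahydro-2H-oxocin-2-yl]ethyl 4-methylbenzenesulfonate
Product: 17 2-[(2R,3R,5Z,8R)-3-[(tert-butyldimethylsilyl)oxy]-8-{[(4-methoxybenzyl)oxy]methyl}-3,4,7,8-tetrahydro-2H-oxocin-2-yl]ethyl 4-methylbenzenesulfonate
Conditions: TBSOTf, 2,6-lutidine, CH2Cl2, −78 °C
Reagents that add atoms: tert-butyldimethylsilyl trifluoromethanesulfonate, CC(C)(C)[Si](C)(C)OS(=O)(=O)C(F)(F)F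
Why: Silyl triflate silylation with a non-nucleophilic base protects the C12 oxygen with retention and removes the internal nucleophile before hydride is applied.

Step 13
Reactants: 17 2-[(2R,3R,5Z,8R)-3-[(tert-butyldimethylsilyl)oxy]-8-{[(4-methoxybenzyl)oxy]methyl}-3,4,7,8-tetrahydro-2H-oxocin-2-yl]ethyl 4-methylbenzenesulfonate
Product: 18 tert-butyl{[(2R,3R,5Z,8R)-2-ethyl-8-{[(4-methoxybenzyl)oxy]methyl}-3,4,7,8-tetrahydro-2H-oxocin-3-yl]oxy}dimethylsilane
Conditions: LiEt3BH, THF, 0 °C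
Reagents that add atoms: none
Why: Hydride SN2 displacement of the primary tosylate (borohydride deoxygenation) turns the arm into the C14–C15 ethyl group while the silyl and PMB ethers are inert.

Step 14
Reactants: 18 tert-butyl{[(2R,3R,5Z,8R)-2-ethyl-8-{[(4-methoxybenzyl)oxy]methyl}-3,4,7,8-tetrahydro-2H-oxocin-3-yl]oxy}dimethylsilane
Product: 19 [(2R,3R,5Z,8R)-3-[(tert-butyldimethylsilyl)oxy]-2-ethyl-3,4,7,8-tetrahydro-2H-oxocin-8-yl]methanol
Conditions: DDQ, CH2Cl2/pH 7 buffer, 0 °C → rt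
Reagents that add atoms: none
Why: Oxidative PMB ether cleavage by DDQ proceeds through the benzylic oxocarbenium ion and so frees O6 without any reducing conditions that would endanger the ring alkene.

Step 15
Reactants: 19 [(2R,3R,5Z,8R)-3-[(tert-butyldimethylsilyl)oxy]-2-ethyl-3,4,7,8-tetrahydro-2H-oxocin-8-yl]methanol
Product: 20 (2R,3R,5Z,8R)-3-[(tert-butyldimethylsilyl)oxy]-2-ethyl-3,4,7,8-tetrahydro-2H-oxocine-8-carbaldehyde
Conditions: Dess–Martin periodinane, NaHCO3, CH2Cl2, 0 °C → rt; used crude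
Reagents that add atoms: none
Why: Buffered Dess–Martin oxidation gives the C6 α-alkoxy aldehyde under conditions mild enough that C7 should not epimerize.

Step 16
Reactants: 20 (2R,3R,5Z,8R)-3-[(tert-butyldimethylsilyl)oxy]-2-ethyl-3,4,7,8-tetrahydro-2H-oxocine-8-carbaldehyde
Product: 21 (1R)-1-[(2R,3R,5Z,8R)-3-[(tert-butyldimethylsilyl)oxy]-2-ethyl-3,4,7,8-tetrahydro-2H-oxocin-8-yl]but-3-en-1-ol
Conditions: MgBr2·OEt2, allyltributylstannane, CH2Cl2, −78 → −20 °C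
Reagents that add atoms: allyltributylstannane, C=CC[Sn](CCCC)(CCCC)CCCC
Why: Chelation-controlled (Keck-type) allylation, in which magnesium bridges the aldehyde oxygen and ring oxygen O7 and the allyl group adds to the carbonyl face opposite the C8 methylene, should set C6 as R (6,7-syn).

Step 17
Reactants: 21 (1R)-1-[(2R,3R,5Z,8R)-3-[(tert-butyldimethylsilyl)oxy]-2-ethyl-3,4,7,8-tetrahydro-2H-oxocin-8-yl]but-3-en-1-ol
Product: 22 (2E,5R)-5-[(2R,3R,5Z,8R)-3-[(tert-butyldimethylsilyl)oxy]-2-ethyl-3,4,7,8-tetrahydro-2H-oxocin-8-yl]-5-hydroxypent-2-enal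
Conditions: crotonaldehyde (excess), second-generation Hoveyda–Grubbs catalyst [RuCl2(H2IMes)(=CH-C6H4-2-O-i-Pr)] (cat.), CH2Cl2, 40 °C
Reagents that add atoms: (E)-crotonaldehyde, C/C=C/C=O
Why: Olefin cross-metathesis engages the fast-initiating terminal alkene in preference to the internal ring cis-alkene and gives the enal as its thermodynamic E isomer, setting the C3=C4 geometry.

Step 18
Reactants: 22 (2E,5R)-5-[(2R,3R,5Z,8R)-3-[(tert-butyldimethylsilyl)oxy]-2-ethyl-3,4,7,8-tetrahydro-2H-oxocin-8-yl]-5-hydroxypent-2-enal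
Product: 23 (1R,3E)-1-[(2R,3R,5Z,8R)-3-[(tert-butyldimethylsilyl)oxy]-2-ethyl-3,4,7,8-tetrahydro-2H-oxocin-8-yl]hex-3-en-5-yn-1-ol
Conditions: TMSCHN2, LDA (2.5 equiv each), THF, −78 °C; then 22, −78 → 0 °C
Reagents that add atoms: (trimethylsilyl)diazomethane, C[Si](C)(C)C=[N+]=[N-]
Why: Colvin rearrangement, in which lithiated silyldiazomethane adds to the aldehyde, loses silanolate and N2 and the alkylidene carbene undergoes a 1,2-hydrogen shift, gives the terminal alkyne with the E alkene intact while the C6 lithium alkoxide stays a spectator.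

Step 19
Reactants: 23 (1R,3E)-1-[(2R,3R,5Z,8R)-3-[(tert-butyldimethylsilyl)oxy]-2-ethyl-3,4,7,8-tetrahydro-2H-oxocin-8-yl]hex-3-en-5-yn-1-ol
Product: 24 (1R,3E)-1-[(2R,3R,5Z,8R)-3-[(tert-butyldimethylsilyl)oxy]-2-ethyl-3,4,7,8-tetrahydro-2H-oxocin-8-yl]hex-3-en-5-yn-1-yl acetate
Conditions: Ac2O, pyridine, DMAP (cat.), CH2Cl2, 0 °C → rt
Reagents that add atoms: acetic anhydride, CC(=O)OC(C)=O
Why: DMAP-catalysed acylation of the only free hydroxyl installs the C6 acetate with retention, after the base-mediated alkyne formation is over.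

Step 20
Reactants: 24 (1R,3E)-1-[(2R,3R,5Z,8R)-3-[(tert-butyldimethylsilyl)oxy]-2-ethyl-3,4,7,8-tetrahydro-2H-oxocin-8-yl]hex-3-en-5-yn-1-yl acetate
Product: 25 (1R,3E)-1-[(2R,3R,5Z,8R)-2-ethyl-3-hydroxy-3,4,7,8-tetrahydro-2H-oxocin-8-yl]hex-3-en-5-yn-1-yl acetate
Conditions: HF·pyridine, THF, 0 °C → rt
Reagents that add atoms: none
Why: Fluoride desilylation under mildly acidic conditions frees the C12 hydroxyl without cleaving the acetate or touching the enyne.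

Step 21
Reactants: 25 (1R,3E)-1-[(2R,3R,5Z,8R)-2-ethyl-3-hydroxy-3,4,7,8-tetrahydro-2H-oxocin-8-yl]hex-3-en-5-yn-1-yl acetate
Product: 26 (1R,3E)-1-[(2R,3S,5Z,8R)-3-bromo-2-ethyl-3,4,7,8-tetrahydro-2H-oxocin-8-yl]hex-3-en-5-yn-1-yl acetate (target)
Conditions: CBr4, P(n-C8H17)3, 1-methylcyclohexene, toluene, 70 °C
Reagents that add atoms: carbon tetrabromide, BrC(Br)(Br)Br
Why: Appel-type bromination displaces the alkoxyphosphonium by bromide with SN2 inversion, turning the 12R alcohol into the 12S bromide trans to the ethyl group.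

Compound list
1 | but-3-yn-1-ol | C#CCCO | starting material
2 | tert-butyl(but-3-yn-1-yloxy)dimethylsilane | C#CCCO[Si](C)(C)C(C)(C)C | intermediate
3 | (S)-glycidol | OC[C@H]1CO1 | starting material
4 | sodium alkoxide of (S)-glycidol | [Na+].[O-]C[C@H]1CO1 | intermediate (not isolated)
5 | (2R)-2-{[(4-methoxybenzyl)oxy]methyl}oxirane | COc1ccc(COC[C@H]2CO2)cc1 | intermediate
6 | lithium 4-[(tert-butyldimethylsilyl)oxy]but-1-yn-1-ide | [Li]C#CCCO[Si](C)(C)C(C)(C)C | intermediate (not isolated)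
7 | (2R)-7-[(tert-butyldimethylsilyl)oxy]-1-[(4-methoxybenzyl)oxy]hept-4-yn-2-ol | COc1ccc(COC[C@H](O)CC#CCCO[Si](C)(C)C(C)(C)C)cc1 | intermediate
8 | (2R,4Z)-7-[(tert-butyldimethylsilyl)oxy]-1-[(4-methoxybenzyl)oxy]hept-4-en-2-ol | COc1ccc(COC[C@H](O)C/C=C\CCO[Si](C)(C)C(C)(C)C)cc1 | intermediate
9 | ethyl propiolate | C#CC(=O)OCC | starting material
10 | ethyl (2E)-3-{[(2R,4Z)-7-[(tert-butyldimethylsilyl)oxy]-1-[(4-methoxybenzyl)oxy]hept-4-en-2-yl]oxy}prop-2-enoate | COc1ccc(COC[C@H](O/C=C/C(=O)OCC)C/C=C\CCO[Si](C)(C)C(C)(C)C)cc1 | intermediate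
11 | ethyl (2E)-3-{[(2R,4Z)-7-hydroxy-1-[(4-methoxybenzyl)oxy]hept-4-en-2-yl]oxy}prop-2-enoate | COc1ccc(COC[C@H](O/C=C/C(=O)OCC)C/C=C\CCO)cc1 | intermediate
12 | ethyl (2E)-3-{[(2R,4Z)-1-[(4-methoxybenzyl)oxy]-7-oxohept-4-en-2-yl]oxy}prop-2-enoate | COc1ccc(COC[C@H](O/C=C/C(=O)OCC)C/C=C\CC=O)cc1 | intermediate
13 | ethyl 2-[(2R,3S,5Z,8R)-3-hydroxy-8-{[(4-methoxybenzyl)oxy]methyl}-3,4,7,8-tetrahydro-2H-oxocin-2-yl]acetate | COc1ccc(COC[C@H]2C/C=C\C[C@H](O)[C@@H](CC(=O)OCC)O2)cc1 | intermediate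
14 | (2R,3R,5Z,8R)-2-(2-ethoxy-2-oxoethyl)-8-{[(4-methoxybenzyl)oxy]methyl}-3,4,7,8-tetrahydro-2H-oxocin-3-yl 4-nitrobenzoate | COc1ccc(COC[C@H]2C/C=C\C[C@@H](OC(=O)c3ccc(cc3)[N+](=O)[O-])[C@@H](CC(=O)OCC)O2)cc1 | intermediate
15 | (2R,3R,5Z,8R)-2-(2-hydroxyethyl)-8-{[(4-methoxybenzyl)oxy]methyl}-3,4,7,8-tetrahydro-2H-oxocin-3-ol | COc1ccc(COC[C@H]2C/C=C\C[C@@H](O)[C@@H](CCO)O2)cc1 | intermediate
16 | 2-[(2R,3R,5Z,8R)-3-hydroxy-8-{[(4-methoxybenzyl)oxy]methyl}-3,4,7,8-tetrahydro-2H-oxocin-2-yl]ethyl 4-methylbenzenesulfonate | COc1ccc(COC[C@H]2C/C=C\C[C@@H](O)[C@@H](CCOS(=O)(=O)c3ccc(C)cc3)O2)cc1 | intermediate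
17 | 2-[(2R,3R,5Z,8R)-3-[(tert-butyldimethylsilyl)oxy]-8-{[(4-methoxybenzyl)oxy]methyl}-3,4,7,8-tetrahydro-2H-oxocin-2-yl]ethyl 4-methylbenzenesulfonate | COc1ccc(COC[C@H]2C/C=C\C[C@@H](O[Si](C)(C)C(C)(C)C)[C@@H](CCOS(=O)(=O)c3ccc(C)cc3)O2)cc1 | intermediate
18 | tert-butyl{[(2R,3R,5Z,8R)-2-ethyl-8-{[(4-methoxybenzyl)oxy]methyl}-3,4,7,8-tetrahydro-2H-oxocin-3-yl]oxy}dimethylsilane | COc1ccc(COC[C@H]2C/C=C\C[C@@H](O[Si](C)(C)C(C)(C)C)[C@@H](CC)O2)cc1 | intermediate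
19 | [(2R,3R,5Z,8R)-3-[(tert-butyldimethylsilyl)oxy]-2-ethyl-3,4,7,8-tetrahydro-2H-oxocin-8-yl]methanol | OC[C@H]1C/C=C\C[C@@H](O[Si](C)(C)C(C)(C)C)[C@@H](CC)O1 | intermediate
20 | (2R,3R,5Z,8R)-3-[(tert-butyldimethylsilyl)oxy]-2-ethyl-3,4,7,8-tetrahydro-2H-oxocine-8-carbaldehyde | O=C[C@H]1C/C=C\C[C@@H](O[Si](C)(C)C(C)(C)C)[C@@H](CC)O1 | intermediate
21 | (1R)-1-[(2R,3R,5Z,8R)-3-[(tert-butyldimethylsilyl)oxy]-2-ethyl-3,4,7,8-tetrahydro-2H-oxocin-8-yl]but-3-en-1-ol | C=CC[C@@H](O)[C@H]1C/C=C\C[C@@H](O[Si](C)(C)C(C)(C)C)[C@@H](CC)O1 | intermediate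
22 | (2E,5R)-5-[(2R,3R,5Z,8R)-3-[(tert-butyldimethylsilyl)oxy]-2-ethyl-3,4,7,8-tetrahydro-2H-oxocin-8-yl]-5-hydroxypent-2-enal | O=C/C=C/C[C@@H](O)[C@H]1C/C=C\C[C@@H](O[Si](C)(C)C(C)(C)C)[C@@H](CC)O1 | intermediate
23 | (1R,3E)-1-[(2R,3R,5Z,8R)-3-[(tert-butyldimethylsilyl)oxy]-2-ethyl-3,4,7,8-tetrahydro-2H-oxocin-8-yl]hex-3-en-5-yn-1-ol | C#C/C=C/C[C@@H](O)[C@H]1C/C=C\C[C@@H](O[Si](C)(C)C(C)(C)C)[C@@H](CC)O1 | intermediate
24 | (1R,3E)-1-[(2R,3R,5Z,8R)-3-[(tert-butyldimethylsilyl)oxy]-2-ethyl-3,4,7,8-tetrahydro-2H-oxocin-8-yl]hex-3-en-5-yn-1-yl acetate | C#C/C=C/C[C@@H](OC(C)=O)[C@H]1C/C=C\C[C@@H](O[Si](C)(C)C(C)(C)C)[C@@H](CC)O1 | intermediate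
25 | (1R,3E)-1-[(2R,3R,5Z,8R)-2-ethyl-3-hydroxy-3,4,7,8-tetrahydro-2H-oxocin-8-yl]hex-3-en-5-yn-1-yl acetate | C#C/C=C/C[C@@H](OC(C)=O)[C@H]1C/C=C\C[C@@H](O)[C@@H](CC)O1 | intermediate
26 | (1R,3E)-1-[(2R,3S,5Z,8R)-3-bromo-2-ethyl-3,4,7,8-tetrahydro-2H-oxocin-8-yl]hex-3-en-5-yn-1-yl acetate | C#C/C=C/C[C@@H](OC(C)=O)[C@H]1C/C=C\C[C@H](Br)[C@@H](CC)O1 | target

Total step count: 21. Longest linear sequence: 20 steps (step 1 then steps 3–21 from 1, or step 2 then steps 3–21 from 3).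

Steps most likely to fail

Step 8 (the proposed method). The ketyl may be reduced further or dimerize before the slow eight-membered closure takes place, or the ring may close with the wrong relative configuration at C12/C13 or C7/C13. The fallback uses known chemistry, sets out from 5 and returns at 18. Epoxide 5 is opened with vinylmagnesium bromide and CuI (cat.) to (2R)-1-[(4-methoxybenzyl)oxy]pent-4-en-2-ol F1. O-Alkylation with bromoacetic acid and NaH gives 2-{[(2R)-1-[(4-methoxybenzyl)oxy]pent-4-en-2-yl]oxy}acetic acid F2. Its pivaloyl mixed anhydride acylates lithiated (S)-4-benzyloxazolidin-2-one to give (4S)-4-benzyl-3-(2-{[(2R)-1-[(4-methoxybenzyl)oxy]pent-4-en-2-yl]oxy}acetyl)-1,3-oxazolidin-2-one F3. An Evans boron syn-aldol reaction (Bu2BOTf, Et3N, CH2Cl2, −78 °C) with freshly made but-3-enal should set C13 and C12 in (4S)-4-benzyl-3-[(2S,3R)-3-hydroxy-2-{[(2R)-1-[(4-methoxybenzyl)oxy]pent-4-en-2-yl]oxy}hex-5-enoyl]-1,3-oxazolidin-2-one F4. Silylation (TBSOTf, 2,6-lutidine) gives (4S)-4-benzyl-3-[(2S,3R)-3-[(tert-butyldimethylsilyl)oxy]-2-{[(2R)-1-[(4-methoxybenzyl)oxy]pent-4-en-2-yl]oxy}hex-5-enoyl]-1,3-oxazolidin-2-one F5. LiBH4 removes the auxiliary to give (2R,3R)-3-[(tert-butyldimethylsilyl)oxy]-2-{[(2R)-1-[(4-methoxybenzyl)oxy]pent-4-en-2-yl]oxy}hex-5-en-1-ol F6. Tosylation gives (2R,3R)-3-[(tert-butyldimethylsilyl)oxy]-2-{[(2R)-1-[(4-methoxybenzyl)oxy]pent-4-en-2-yl]oxy}hex-5-en-1-yl 4-methylbenzenesulfonate F7. Me2CuLi displaces the tosylate to give tert-butyl{[(4R,5R)-5-{[(2R)-1-[(4-methoxybenzyl)oxy]pent-4-en-2-yl]oxy}hept-1-en-4-yl]oxy}dimethylsilane F8. Ring-closing metathesis with the second-generation Grubbs catalyst [RuCl2(=CHPh)(H2IMes)(PCy3)] at high dilution, helped by the gauche arrangement of the C12 and C13 oxygens, closes C9=C10 and delivers 18 with C12 already in the needed configuration.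

Step 9. The alkoxyphosphonium ion at the hindered ring carbinol may eliminate toward the allylic C11 hydrogens (diene formation), or activation may be too slow for clean SN2 inversion. The fallback inverts by oxidation and reduction, sets out from 13 and returns at 15. Buffered Dess–Martin oxidation gives ethyl 2-[(2R,5Z,8R)-8-{[(4-methoxybenzyl)oxy]methyl}-3-oxo-3,4,7,8-tetrahydro-2H-oxocin-2-yl]acetate F9. LiB(s-Bu)3H in THF at −78 °C should deliver hydride to the ketone face away from the C13 arm and give ethyl 2-[(2R,3R,5Z,8R)-3-hydroxy-8-{[(4-methoxybenzyl)oxy]methyl}-3,4,7,8-tetrahydro-2H-oxocin-2-yl]acetate F10. LiBH4 reduction of F10 gives diol 15.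

Step 17. The ruthenium carbene may engage the ring cis-alkene (ring opening or oligomerization) in competition with the terminal alkene, or the catalyst may die before conversion is complete. The fallback avoids metathesis and the carbene-based alkyne synthesis, sets out from 20 and returns at 23. Chelation-controlled propargylation of 20 with allenyltributylstannane and MgBr2·OEt2 gives (1R)-1-[(2R,3R,5Z,8R)-3-[(tert-butyldimethylsilyl)oxy]-2-ethyl-3,4,7,8-tetrahydro-2H-oxocin-8-yl]but-3-yn-1-ol F11. Hydrozirconation with excess Cp2Zr(H)Cl followed by iodine gives (1R,3E)-1-[(2R,3R,5Z,8R)-3-[(tert-butyldimethylsilyl)oxy]-2-ethyl-3,4,7,8-tetrahydro-2H-oxocin-8-yl]-4-iodobut-3-en-1-ol F12. Sonogashira coupling with trimethylsilylacetylene (Pd(PPh3)4, CuI, i-Pr2NH) gives (1R,3E)-1-[(2R,3R,5Z,8R)-3-[(tert-butyldimethylsilyl)oxy]-2-ethyl-3,4,7,8-tetrahydro-2H-oxocin-8-yl]-6-(trimethylsilyl)hex-3-en-5-yn-1-ol F13. K2CO3 in MeOH removes the alkyne silyl group and returns 23.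

Further compounds
F1 | step 8 | (2R)-1-[(4-methoxybenzyl)oxy]pent-4-en-2-ol | COc1ccc(COC[C@H](O)CC=C)cc1
F2 | step 8 | 2-{[(2R)-1-[(4-methoxybenzyl)oxy]pent-4-en-2-yl]oxy}acetic acid | COc1ccc(COC[C@H](OCC(=O)O)CC=C)cc1
F3 | step 8 | (4S)-4-benzyl-3-(2-{[(2R)-1-[(4-methoxybenzyl)oxy]pent-4-en-2-yl]oxy}acetyl)-1,3-oxazolidin-2-one | COc1ccc(COC[C@H](OCC(=O)N2[C@@H](Cc3ccccc3)COC2=O)CC=C)cc1
F4 | step 8 | (4S)-4-benzyl-3-[(2S,3R)-3-hydroxy-2-{[(2R)-1-[(4-methoxybenzyl)oxy]pent-4-en-2-yl]oxy}hex-5-enoyl]-1,3-oxazolidin-2-one | COc1ccc(COC[C@H](O[C@@H]([C@H](O)CC=C)C(=O)N2[C@@H](Cc3ccccc3)COC2=O)CC=C)cc1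
F5 | step 8 | (4S)-4-benzyl-3-[(2S,3R)-3-[(tert-butyldimethylsilyl)oxy]-2-{[(2R)-1-[(4-methoxybenzyl)oxy]pent-4-en-2-yl]oxy}hex-5-enoyl]-1,3-oxazolidin-2-one | COc1ccc(COC[C@H](O[C@@H]([C@H](O[Si](C)(C)C(C)(C)C)CC=C)C(=O)N2[C@@H](Cc3ccccc3)COC2=O)CC=C)cc1
F6 | step 8 | (2R,3R)-3-[(tert-butyldimethylsilyl)oxy]-2-{[(2R)-1-[(4-methoxybenzyl)oxy]pent-4-en-2-yl]oxy}hex-5-en-1-ol | COc1ccc(COC[C@H](O[C@@H]([C@H](O[Si](C)(C)C(C)(C)C)CC=C)CO)CC=C)cc1
F7 | step 8 | (2R,3R)-3-[(tert-butyldimethylsilyl)oxy]-2-{[(2R)-1-[(4-methoxybenzyl)oxy]pent-4-en-2-yl]oxy}hex-5-en-1-yl 4-methylbenzenesulfonate | COc1ccc(COC[C@H](O[C@@H]([C@H](O[Si](C)(C)C(C)(C)C)CC=C)COS(=O)(=O)c2ccc(C)cc2)CC=C)cc1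
F8 | step 8 | tert-butyl{[(4R,5R)-5-{[(2R)-1-[(4-methoxybenzyl)oxy]pent-4-en-2-yl]oxy}hept-1-en-4-yl]oxy}dimethylsilane | COc1ccc(COC[C@H](O[C@@H]([C@H](O[Si](C)(C)C(C)(C)C)CC=C)CC)CC=C)cc1
F9 | step 9 | ethyl 2-[(2R,5Z,8R)-8-{[(4-methoxybenzyl)oxy]methyl}-3-oxo-3,4,7,8-tetrahydro-2H-oxocin-2-yl]acetate | COc1ccc(COC[C@H]2C/C=C\CC(=O)[C@@H](CC(=O)OCC)O2)cc1
F10 | step 9 | ethyl 2-[(2R,3R,5Z,8R)-3-hydroxy-8-{[(4-methoxybenzyl)oxy]methyl}-3,4,7,8-tetrahydro-2H-oxocin-2-yl]acetate | COc1ccc(COC[C@H]2C/C=C\C[C@@H](O)[C@@H](CC(=O)OCC)O2)cc1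
F11 | step 17 | (1R)-1-[(2R,3R,5Z,8R)-3-[(tert-butyldimethylsilyl)oxy]-2-ethyl-3,4,7,8-tetrahydro-2H-oxocin-8-yl]but-3-yn-1-ol | C#CC[C@@H](O)[C@H]1C/C=C\C[C@@H](O[Si](C)(C)C(C)(C)C)[C@@H](CC)O1
F12 | step 17 | (1R,3E)-1-[(2R,3R,5Z,8R)-3-[(tert-butyldimethylsilyl)oxy]-2-ethyl-3,4,7,8-tetrahydro-2H-oxocin-8-yl]-4-iodobut-3-en-1-ol | I/C=C/C[C@@H](O)[C@H]1C/C=C\C[C@@H](O[Si](C)(C)C(C)(C)C)[C@@H](CC)O1
F13 | step 17 | (1R,3E)-1-[(2R,3R,5Z,8R)-3-[(tert-butyldimethylsilyl)oxy]-2-ethyl-3,4,7,8-tetrahydro-2H-oxocin-8-yl]-6-(trimethylsilyl)hex-3-en-5-yn-1-ol | C[Si](C)(C)C#C/C=C/C[C@@H](O)[C@H]1C/C=C\C[C@@H](O[Si](C)(C)C(C)(C)C)[C@@H](CC)O1
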